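The route cuts ring A from the pyranone at its two fusion atoms, the ether bond O1–C8a and the ketone bond C4–C4a. In the key step the cesium salt of a 2-arylacrylic acid that already carries ring B and its prenyl group meets 3,5-bis(benzyloxy)benzyne. The aryne inserts into the acyl C–O bond and the resulting phenoxide closes ring C by oxa-Michael addition, so the isoflavanone skeleton arises in one operation. The step exploits the ortho relation of O1 and C4 on C8a/C4a of the phloroglucinol-type ring A, whose C5 oxygen next to C4a steers the regiochemistry. C3 is set afterwards by dynamic kinetic resolution, the epoxide by Shi epoxidation.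

Key step: step 8

Assumption: the target is read as the (3S)-isoflavanone with an (R)-configured epoxide carbon, and 3,5-bis(benzyloxy)phenol and 3-bromo-4,5-dihydroxybenzaldehyde are taken as commercial.

Step 1
Reactants: 1 3,5-bis(benzyloxy)phenol
Product: 2 3,5-bis(benzyloxy)phenyl N-(propan-2-yl)carbamate
Conditions: i-PrNCO, Et3N (cat.), CH2Cl2, rt
Reagents that add atoms: isopropyl isocyanate CC(C)N=C=O
Why: Amine-catalysed addition of the phenol to the isocyanate (O-carbamoylation) installs a directing group for ortho-metalation that can later be removed under mild base.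

Step 2
Reactants: 2 3,5-bis(benzyloxy)phenyl N-(propan-2-yl)carbamate
Product: 6 3,5-bis(benzyloxy)-2-(trimethylsilyl)phenyl N-(propan-2-yl)carbamate, via N-silyl carbamate 3 (not isolated), via aryllithium 4 (not isolated), via N-silyl arylsilane 5 (not isolated)
Conditions: TBSOTf, TMEDA, Et2O, 0 °C to rt; n-BuLi, TMEDA, −78 °C; TMSCl, −78 °C to rt; aq. NaHSO4 work-up
Reagents that add atoms: chlorotrimethylsilane C[Si](C)(C)Cl; tert-butyldimethylsilyl trifluoromethanesulfonate CC(C)(C)[Si](C)(C)OS(=O)(=O)C(F)(F)F (its silyl group is carried only by 3, 4 and 5)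
Why: Directed ortho-metalation (Snieckus type): after in situ N-silylation the carbamate directs lithiation to the position between it and a benzyloxy group (both such positions are equivalent), TMSCl traps the aryllithium and the N–Si bond is hydrolysed on work-up.

Step 3
Reactants: 6 3,5-bis(benzyloxy)-2-(trimethylsilyl)phenyl N-(propan-2-yl)carbamate
Product: 8 3,5-bis(benzyloxy)-2-(trimethylsilyl)phenyl trifluoromethanesulfonate, via silylphenol 7 (not isolated)
Conditions: DBU, Et2NH, MeCN, 40 °C; then PhNTf2, rt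
Reagents that add atoms: N-phenylbis(trifluoromethanesulfonimide) O=S(=O)(N(c1ccccc1)S(=O)(=O)C(F)(F)F)C(F)(F)F
Why: Base-induced E1cB cleavage of the N–H carbamate frees the phenoxide (the isocyanate is scavenged by Et2NH as a urea), and O-triflation with PhNTf2 in the same flask gives the Kobayashi-type aryne precursor.

Step 4
Reactants: 9 3-bromo-4,5-dihydroxybenzaldehyde
Product: 10 3,4-bis(benzyloxy)-5-bromobenzaldehyde
Conditions: BnBr, K2CO3, DMF, 60 °C
Reagents that add atoms: benzyl bromide BrCc1ccccc1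
Why: Williamson etherification of both catechol hydroxyls gives benzyl ethers that withstand fluoride, base, hydride and oxidants and leave by neutral hydrogenolysis at the end.

Step 5
Reactants: 10 3,4-bis(benzyloxy)-5-bromobenzaldehyde
Product: 11 3,4-bis(benzyloxy)-5-(3-methylbut-2-en-1-yl)benzaldehyde
Conditions: tributyl(prenyl)stannane, Pd(PPh3)4, DMF, 100 °C
Reagents that add atoms: tributyl(3-methylbut-2-en-1-yl)stannane CCCC[Sn](CCCC)(CCCC)CC=C(C)C
Why: Stille coupling of the aryl bromide with the prenylstannane should give the linear prenyl arene because C–C bond formation occurs at the less hindered allyl terminus, and the aldehyde is tolerated.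

Step 6
Reactants: 11 3,4-bis(benzyloxy)-5-(3-methylbut-2-en-1-yl)benzaldehyde
Product: 12 1,2-bis(benzyloxy)-5-ethynyl-3-(3-methylbut-2-en-1-yl)benzene
Conditions: dimethyl (1-diazo-2-oxopropyl)phosphonate, K2CO3, MeOH, rt
Reagents that add atoms: dimethyl (1-diazo-2-oxopropyl)phosphonate COP(=O)(OC)C(=[N+]=[N-])C(C)=O
Why: The Ohira–Bestmann modification of the Seyferth–Gilbert homologation converts the non-enolizable aryl aldehyde into the terminal alkyne under mild basic conditions that leave the prenyl group and the benzyl ethers untouched.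

Step 7
Reactants: 12 1,2-bis(benzyloxy)-5-ethynyl-3-(3-methylbut-2-en-1-yl)benzene
Product: 13 2-[3,4-bis(benzyloxy)-5-(3-methylbut-2-en-1-yl)phenyl]prop-2-enoic acid
Conditions: Pd(OAc)2 (cat.), Xantphos, HCO2H, Ac2O (cat.), toluene, 80 °C
Reagents that add atoms: formic acid OC=O
Why: Palladium-catalysed Markovnikov hydrocarboxylation of the terminal aryl alkyne, with formic acid as the source of both hydride and CO, gives the branched 2-arylacrylic acid, while the hindered trisubstituted prenyl olefin should not react.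

Step 8
Reactants: 13 2-[3,4-bis(benzyloxy)-5-(3-methylbut-2-en-1-yl)phenyl]prop-2-enoic acid and 8 3,5-bis(benzyloxy)-2-(trimethylsilyl)phenyl trifluoromethanesulfonate
Product: 16 rac-5,7-bis(benzyloxy)-3-[3,4-bis(benzyloxy)-5-(3-methylbut-2-en-1-yl)phenyl]-2,3-dihydro-4H-chromen-4-one, via aryne 14 (not isolated), via hydroxyaryl enone 15 (not isolated)
Conditions: CsF (4 equiv), 8 (1.5 equiv), THF, 125 °C, sealed tube
Reagents that add atoms: none
Why: Fluoride unmasks 3,5-bis(benzyloxy)benzyne 14, and the cesium carboxylate of 13 adds through oxygen to the aryne carbon remote from the flanking benzyloxy group (the future C8a), which places the aryl anion at the future C4a, where the adjacent C–O bond stabilizes it inductively. This anion attacks the neighbouring ester carbonyl (4-exo-trig) and the four-membered alkoxide opens to the 2-acylphenoxide of 15, a net insertion of the aryne into the acyl C–O bond that forms O1–C8a and C4–C4a; the closest known reaction type is the carboxylic acid–aryne C–O insertion that gives ortho-hydroxyaryl ketones and, from unsaturated acids, chroman-4-ones. Ring C then closes by 6-endo-trig oxa-Michael addition of the phenoxide to the 2-aryl enone (bond O1–C2), and the enolate is protonated by the hydrogen fluoride equivalent released from the acid. C3 arises in this unselective protonation, so 16 is expected as the racemate, which is acceptable because C3 is epimerizable and is set in step 9. The step needs regioselective aryne capture, secured by the benzyloxy group ortho to one aryne carbon, and carboxylate O-attack faster than ene or cycloaddition reactions at the styrene unit, secured by the ionic nucleophile and by the hot aprotic medium, which favours acyl transfer over protonation of the aryl anion.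

Step 9
Reactants: 16 rac-5,7-bis(benzyloxy)-3-[3,4-bis(benzyloxy)-5-(3-methylbut-2-en-1-yl)phenyl]-2,3-dihydro-4H-chromen-4-one
Product: 17 (3S,4S)-5,7-bis(benzyloxy)-3-[3,4-bis(benzyloxy)-5-(3-methylbut-2-en-1-yl)phenyl]-3,4-dihydro-2H-chromen-4-ol
Conditions: RuCl[(S,S)-TsDPEN](p-cymene) (cat.), HCO2H/Et3N (amine in excess), EtOAc, 40 °C
Reagents that add atoms: none
Why: Noyori–Ikariya asymmetric transfer hydrogenation with dynamic kinetic resolution: the (S,S)-TsDPEN ruthenium hydride sets C4 as S under catalyst control while amine-mediated enolization interconverts the C3 epimers, and the faster-reacting epimer leads to the cis alcohol, so C3 is fixed as S.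

Step 10
Reactants: 17 (3S,4S)-5,7-bis(benzyloxy)-3-[3,4-bis(benzyloxy)-5-(3-methylbut-2-en-1-yl)phenyl]-3,4-dihydro-2H-chromen-4-ol
Product: 18 (3S,4S)-5,7-bis(benzyloxy)-3-[3,4-bis(benzyloxy)-5-{[(2R)-3,3-dimethyloxiran-2-yl]methyl}phenyl]-3,4-dihydro-2H-chromen-4-ol
Conditions: D-fructose-derived Shi ketone (0.3 equiv), Oxone (2KHSO5·KHSO4·K2SO4), K2CO3, Bu4NHSO4, MeCN/dimethoxymethane/aq. Na2B4O7–Na2EDTA buffer, 0 °C
Reagents that add atoms: potassium peroxymonosulfate (the active salt of Oxone) [K+].[O-]S(=O)(=O)OO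
Why: Shi asymmetric epoxidation: the chiral dioxirane transfers oxygen to the trisubstituted prenyl olefin through a spiro transition state, the D-fructose-derived ketone setting the (R)-epoxide under catalyst control, while the basic medium spares the acid-labile benzylic alcohol and no free phenol is present to be oxidized.

Step 11
Reactants: 18 (3S,4S)-5,7-bis(benzyloxy)-3-[3,4-bis(benzyloxy)-5-{[(2R)-3,3-dimethyloxiran-2-yl]methyl}phenyl]-3,4-dihydro-2H-chromen-4-ol
Product: 19 (3S)-5,7-bis(benzyloxy)-3-[3,4-bis(benzyloxy)-5-{[(2R)-3,3-dimethyloxiran-2-yl]methyl}phenyl]-2,3-dihydro-4H-chromen-4-one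
Conditions: Dess–Martin periodinane, NaHCO3, CH2Cl2, 0 °C to rt
Reagents that add atoms: none
Why: Dess–Martin oxidation returns the C4 ketone under buffered, non-enolizing conditions, so the C3 configuration set in step 9 and the epoxide should both be preserved.

Step 12
Reactants: 19 (3S)-5,7-bis(benzyloxy)-3-[3,4-bis(benzyloxy)-5-{[(2R)-3,3-dimethyloxiran-2-yl]methyl}phenyl]-2,3-dihydro-4H-chromen-4-one
Product: 20 (3S)-3-(3-{[(2R)-3,3-dimethyloxiran-2-yl]methyl}-4,5-dihydroxyphenyl)-5,7-dihydroxy-2,3-dihydro-4H-chromen-4-one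
Conditions: H2 (1 atm), 10% Pd/C, EtOAc, rt, stopped at full conversion
Reagents that add atoms: none
Why: Neutral catalytic hydrogenolysis cleaves the four benzyl aryl ethers, whereas the non-benzylic trisubstituted epoxide, the chelated aryl ketone and the C3 center, which sees neither acid nor base, should survive.

Compound list
1 | 3,5-bis(benzyloxy)phenol | Oc1cc(OCc2ccccc2)cc(OCc2ccccc2)c1 | starting material
2 | 3,5-bis(benzyloxy)phenyl N-(propan-2-yl)carbamate | CC(C)NC(=O)Oc1cc(OCc2ccccc2)cc(OCc2ccccc2)c1 | intermediate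
3 | 3,5-bis(benzyloxy)phenyl N-(tert-butyldimethylsilyl)-N-(propan-2-yl)carbamate | CC(C)N(C(=O)Oc1cc(OCc2ccccc2)cc(OCc2ccccc2)c1)[Si](C)(C)C(C)(C)C | intermediate
4 | 2-lithio derivative of 3 (aryllithium) | CC(C)N(C(=O)Oc1cc(OCc2ccccc2)cc(OCc2ccccc2)c1[Li])[Si](C)(C)C(C)(C)C | intermediate
5 | 3,5-bis(benzyloxy)-2-(trimethylsilyl)phenyl N-(tert-butyldimethylsilyl)-N-(propan-2-yl)carbamate | CC(C)N(C(=O)Oc1cc(OCc2ccccc2)cc(OCc2ccccc2)c1[Si](C)(C)C)[Si](C)(C)C(C)(C)C | intermediate
6 | 3,5-bis(benzyloxy)-2-(trimethylsilyl)phenyl N-(propan-2-yl)carbamate | CC(C)NC(=O)Oc1cc(OCc2ccccc2)cc(OCc2ccccc2)c1[Si](C)(C)C | intermediate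
7 | 3,5-bis(benzyloxy)-2-(trimethylsilyl)phenol | C[Si](C)(C)c1c(O)cc(OCc2ccccc2)cc1OCc1ccccc1 | intermediate
8 | 3,5-bis(benzyloxy)-2-(trimethylsilyl)phenyl trifluoromethanesulfonate | C[Si](C)(C)c1c(OS(=O)(=O)C(F)(F)F)cc(OCc2ccccc2)cc1OCc1ccccc1 | intermediate
9 | 3-bromo-4,5-dihydroxybenzaldehyde | O=Cc1cc(O)c(O)c(Br)c1 | starting material
10 | 3,4-bis(benzyloxy)-5-bromobenzaldehyde | O=Cc1cc(Br)c(OCc2ccccc2)c(OCc2ccccc2)c1 | intermediate
11 | 3,4-bis(benzyloxy)-5-(3-methylbut-2-en-1-yl)benzaldehyde | CC(C)=CCc1cc(C=O)cc(OCc2ccccc2)c1OCc1ccccc1 | intermediate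
12 | 1,2-bis(benzyloxy)-5-ethynyl-3-(3-methylbut-2-en-1-yl)benzene | CC(C)=CCc1cc(C#C)cc(OCc2ccccc2)c1OCc1ccccc1 | intermediate
13 | 2-[3,4-bis(benzyloxy)-5-(3-methylbut-2-en-1-yl)phenyl]prop-2-enoic acid | CC(C)=CCc1cc(C(=C)C(=O)O)cc(OCc2ccccc2)c1OCc1ccccc1 | intermediate
14 | 3,5-bis(benzyloxy)benzyne (1,2-didehydro-3,5-bis(benzyloxy)benzene) | C1#CC(OCc2ccccc2)=CC(OCc2ccccc2)=C1 | intermediate
15 | 1-[2,4-bis(benzyloxy)-6-hydroxyphenyl]-2-[3,4-bis(benzyloxy)-5-(3-methylbut-2-en-1-yl)phenyl]prop-2-en-1-one (formed as its cesium phenoxide) | CC(C)=CCc1cc(C(=C)C(=O)c2c(O)cc(OCc3ccccc3)cc2OCc2ccccc2)cc(OCc2ccccc2)c1OCc1ccccc1 | intermediate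
16 | rac-5,7-bis(benzyloxy)-3-[3,4-bis(benzyloxy)-5-(3-methylbut-2-en-1-yl)phenyl]-2,3-dihydro-4H-chromen-4-one | CC(C)=CCc1cc(C2COc3cc(OCc4ccccc4)cc(OCc4ccccc4)c3C2=O)cc(OCc2ccccc2)c1OCc1ccccc1 | intermediate
17 | (3S,4S)-5,7-bis(benzyloxy)-3-[3,4-bis(benzyloxy)-5-(3-methylbut-2-en-1-yl)phenyl]-3,4-dihydro-2H-chromen-4-ol (cis) | CC(C)=CCc1cc([C@H]2COc3cc(OCc4ccccc4)cc(OCc4ccccc4)c3[C@H]2O)cc(OCc2ccccc2)c1OCc1ccccc1 | intermediate
18 | (3S,4S)-5,7-bis(benzyloxy)-3-[3,4-bis(benzyloxy)-5-{[(2R)-3,3-dimethyloxiran-2-yl]methyl}phenyl]-3,4-dihydro-2H-chromen-4-ol | CC1(C)O[C@@H]1Cc1cc([C@H]2COc3cc(OCc4ccccc4)cc(OCc4ccccc4)c3[C@H]2O)cc(OCc2ccccc2)c1OCc1ccccc1 | intermediate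
19 | (3S)-5,7-bis(benzyloxy)-3-[3,4-bis(benzyloxy)-5-{[(2R)-3,3-dimethyloxiran-2-yl]methyl}phenyl]-2,3-dihydro-4H-chromen-4-one | CC1(C)O[C@@H]1Cc1cc([C@H]2COc3cc(OCc4ccccc4)cc(OCc4ccccc4)c3C2=O)cc(OCc2ccccc2)c1OCc1ccccc1 | intermediate
20 | (3S)-3-(3-{[(2R)-3,3-dimethyloxiran-2-yl]methyl}-4,5-dihydroxyphenyl)-5,7-dihydroxy-2,3-dihydro-4H-chromen-4-one | CC1(C)O[C@@H]1Cc1cc([C@H]2COc3cc(O)cc(O)c3C2=O)cc(O)c1O | target

Total step count: 12. Longest linear sequence: 9 steps (from 9 to 20, steps 4 to 12).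

Steps most likely to fail

1. Step 8. What may go wrong: thermal oligomerization of the 2-arylacrylate, its consumption by the aryne through ene or cycloaddition pathways at the styrene unit, or conjugate addition of carboxylate or fluoride before the acyl transfer. The fallback sets out from aldehyde 11 (with triflate 8) and comes back to the route at 16. Reductive cyanation of 11 with TosMIC (t-BuOK, dimethoxyethane, −30 °C, then MeOH, reflux; van Leusen reaction) should give 2-[3,4-bis(benzyloxy)-5-(3-methylbut-2-en-1-yl)phenyl]acetonitrile F1. Hydrolysis (KOH, EtOH/H2O, reflux, then acidification) should give the arylacetic acid F2. The same carboxylic acid–aryne C–O insertion with 8 (CsF, THF, 125 °C), now on a saturated acid that offers neither a Michael acceptor nor a styrene, should give the 2-hydroxydeoxybenzoin F3. Heating F3 with paraformaldehyde and Et2NH in EtOH (Mannich methylenation, amine elimination and oxa-Michael closure in one flask) should then give 16.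

2. Step 12. What may go wrong: hydrogenolytic or trace-acid opening of the epoxide on the catalyst surface, including 5-exo attack by the newly freed ortho hydroxyl. The fallback sets out from 16 and ends at the target 20. The four benzyl ethers of 16 would be removed before any epoxide exists (BCl3, pentamethylbenzene, CH2Cl2, −78 °C) to give the racemic tetraphenol F6, which would be silylated (TBSCl, imidazole, DMAP, DMF) to the tetrakis(tert-butyldimethylsilyl) ether F7. The conditions of steps 9 to 11 would then be applied in the silyl series, giving in turn the cis-alcohol F8, the epoxy alcohol F9 and the epoxy ketone F10. Buffered fluoride (Et3N·3HF, THF, 0 °C) would finally release 20 without hydrogen or a metal surface.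

3. Step 9. What may go wrong: slow hydride transfer to the electron-rich ketone shielded by the peri benzyloxy group, C3 enolization too slow for efficient dynamic resolution, or ionization of the trioxygenated benzylic alcohol in the formate medium. The fallback sets out from 16 and comes back to the route at 17. Ketone 16 would be converted into its trimethylsilyl enol ether F4 (KN(SiMe3)2, TMSCl, THF, −78 °C). Catalytic enantioselective protonation of F4 with a BINOL-derived N-triflyl thiophosphoramide and phenol as the stoichiometric proton source (toluene, rt), with the catalyst enantiomer chosen accordingly, should give the (3S)-ketone F5. Reduction with LiBH(s-Bu)3 (THF, −78 °C), which delivers hydride to the face opposite the C3 aryl group, should then give the cis-alcohol 17.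

Further compounds
F1 | step 8 | 2-[3,4-bis(benzyloxy)-5-(3-methylbut-2-en-1-yl)phenyl]acetonitrile | CC(C)=CCc1cc(CC#N)cc(OCc2ccccc2)c1OCc1ccccc1
F2 | step 8 | 2-[3,4-bis(benzyloxy)-5-(3-methylbut-2-en-1-yl)phenyl]acetic acid | CC(C)=CCc1cc(CC(=O)O)cc(OCc2ccccc2)c1OCc1ccccc1
F3 | step 8 | 1-[2,4-bis(benzyloxy)-6-hydroxyphenyl]-2-[3,4-bis(benzyloxy)-5-(3-methylbut-2-en-1-yl)phenyl]ethan-1-one | CC(C)=CCc1cc(CC(=O)c2c(O)cc(OCc3ccccc3)cc2OCc2ccccc2)cc(OCc2ccccc2)c1OCc1ccccc1
F4 | step 9 | 5,7-bis(benzyloxy)-3-[3,4-bis(benzyloxy)-5-(3-methylbut-2-en-1-yl)phenyl]-4-(trimethylsilyloxy)-2H-chromene | CC(C)=CCc1cc(C2=C(O[Si](C)(C)C)c3c(OCc4ccccc4)cc(OCc4ccccc4)cc3OC2)cc(OCc2ccccc2)c1OCc1ccccc1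
F5 | step 9 | (3S)-5,7-bis(benzyloxy)-3-[3,4-bis(benzyloxy)-5-(3-methylbut-2-en-1-yl)phenyl]-2,3-dihydro-4H-chromen-4-one | CC(C)=CCc1cc([C@H]2COc3cc(OCc4ccccc4)cc(OCc4ccccc4)c3C2=O)cc(OCc2ccccc2)c1OCc1ccccc1
F6 | step 12 | rac-3-[3,4-dihydroxy-5-(3-methylbut-2-en-1-yl)phenyl]-5,7-dihydroxy-2,3-dihydro-4H-chromen-4-one | CC(C)=CCc1cc(C2COc3cc(O)cc(O)c3C2=O)cc(O)c1O
F7 | step 12 | rac-5,7-bis(tert-butyldimethylsilyloxy)-3-[3,4-bis(tert-butyldimethylsilyloxy)-5-(3-methylbut-2-en-1-yl)phenyl]-2,3-dihydro-4H-chromen-4-one | CC(C)=CCc1cc(C2COc3cc(O[Si](C)(C)C(C)(C)C)cc(O[Si](C)(C)C(C)(C)C)c3C2=O)cc(O[Si](C)(C)C(C)(C)C)c1O[Si](C)(C)C(C)(C)C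
F8 | step 12 | (3S,4S)-5,7-bis(tert-butyldimethylsilyloxy)-3-[3,4-bis(tert-butyldimethylsilyloxy)-5-(3-methylbut-2-en-1-yl)phenyl]-3,4-dihydro-2H-chromen-4-ol | CC(C)=CCc1cc([C@H]2COc3cc(O[Si](C)(C)C(C)(C)C)cc(O[Si](C)(C)C(C)(C)C)c3[C@H]2O)cc(O[Si](C)(C)C(C)(C)C)c1O[Si](C)(C)C(C)(C)C
F9 | step 12 | (3S,4S)-5,7-bis(tert-butyldimethylsilyloxy)-3-[3,4-bis(tert-butyldimethylsilyloxy)-5-{[(2R)-3,3-dimethyloxiran-2-yl]methyl}phenyl]-3,4-dihydro-2H-chromen-4-ol | CC1(C)O[C@@H]1Cc1cc([C@H]2COc3cc(O[Si](C)(C)C(C)(C)C)cc(O[Si](C)(C)C(C)(C)C)c3[C@H]2O)cc(O[Si](C)(C)C(C)(C)C)c1O[Si](C)(C)C(C)(C)C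
F10 | step 12 | (3S)-5,7-bis(tert-butyldimethylsilyloxy)-3-[3,4-bis(tert-butyldimethylsilyloxy)-5-{[(2R)-3,3-dimethyloxiran-2-yl]methyl}phenyl]-2,3-dihydro-4H-chromen-4-one | CC1(C)O[C@@H]1Cc1cc([C@H]2COc3cc(O[Si](C)(C)C(C)(C)C)cc(O[Si](C)(C)C(C)(C)C)c3C2=O)cc(O[Si](C)(C)C(C)(C)C)c1O[Si](C)(C)C(C)(C)C
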